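**Plan**
1. Retrosynthetic cuts, in order: the O–acetyl bond; C13–CH3 and C14–C15 (a C13≡C14 alkyne); C9–C11 (a butynyl nucleophile on a C9 ketone); C1–C2 and C3–C4 of ring A (a two-carbon vinyl unit); C10–C1 and C10–CH3 (two enolate alkylations of (R)-carvone).
2. Enabling feature: in ring A the gem-dimethyl carbon C4 (on C5) and the CH2 carbon C1 (on the quaternary C10) are joined by an unsubstituted C2–C3 bridge and sit trans on ring B. C4 can therefore be a tertiary radical born from an isopropenyl group, C1 an aldehyde carbon, and C2–C3 a vinylphosphonium salt.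
3. Forward: ring B is the carvone ring; ring A is annulated onto it in one operation (radical addition, then ring-closing Wittig); the chain is joined at C9, the C8 carbinol is set, and the E-alkene and acetate come last.
4. Stereochemistry: C5 from (R)-carvone; C10 by alkylation anti to the isopropenyl group; C9 by palladium hydride delivery with inversion of a 9β-carbonate; C8 by α-face epoxidation and hydride opening; 13E by syn-carbometalation.
5. Helpers: the C1 aldehyde oxygen leaves as Ph3PO in the key step, the C1=C2 bond is hydrogenated, the C9 oxygen leaves as carbonate, and the alkyne silyl group is cleaved.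

Key step: step 4

Remark: labdane numbering is used for atoms throughout; the target is read as the normal-series labdane (5S,8R,9R,10S,13E). Compound 2 is carried as a mixture of C10 epimers because this centre is re-enolised in step 2.

Step 1
Reactants: 1 (R)-(−)-carvone
Product: 2 (5R,6S)-2,6-dimethyl-5-(prop-1-en-2-yl)cyclohex-2-en-1-one (trans-6-methylcarvone, with its 6-epimer)
Conditions: LiN(iPr)2, THF, −78 °C; MeI, −78 to 0 °C
Reagents that add atoms: iodomethane, CI
Why: Kinetic deprotonation at the α′ CH2 and C-methylation of the cross-conjugated lithium enolate (enolate alkylation) is standard for carvone; the new centre should form mainly trans to the isopropenyl group but is re-enolised in step 2, so its configuration does not matter.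

Step 2
Reactants: 2 trans-6-methylcarvone
Product: 3 (5S,6R)-6-(hydroxymethyl)-2,6-dimethyl-5-(prop-1-en-2-yl)cyclohex-2-en-1-one
Conditions: LiN(iPr)2, THF, −78 °C; CH2O (gas, from cracked paraformaldehyde), −78 °C; AcOH quench at −78 °C
Reagents that add atoms: formaldehyde, C=O
Why: Aldol hydroxymethylation of the tetrasubstituted lithium enolate should take place on the face anti to the neighbouring isopropenyl group, which sets the quaternary C10 with CH2OH trans and CH3 cis to the C5 substituent, and the cold acidic quench forestalls the retro-aldol reaction.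

Step 3
Reactants: 3 hydroxymethyl ketone
Product: 4 (1R,6S)-1,3-dimethyl-2-oxo-6-(prop-1-en-2-yl)cyclohex-3-ene-1-carbaldehyde
Conditions: Dess–Martin periodinane, CH2Cl2, 0 °C to rt
Reagents that add atoms: none
Why: Dess–Martin oxidation should convert the neopentyl primary alcohol into the aldehyde under neutral conditions that spare both alkenes and cannot epimerise the non-enolisable quaternary centre.

Step 4
Reactants: 4 keto aldehyde; 5 vinyltriphenylphosphonium bromide
Product: 7 (4aS,8aS)-2,5,5,8a-tetramethyl-4a,5,6,8a-tetrahydronaphthalen-1(4H)-one, via phosphonium ylide 6 (not isolated)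
Conditions: Fe(acac)3 (30 mol%), Ph(iPrO)SiH2 (2 equiv), 5 (2 equiv), CH2Cl2/THF (anhydrous, degassed), rt to 40 °C; aq. NaHCO3 work-up
Reagents that add atoms: none
Why: Proposed new method: hydrogen-atom transfer from an iron hydride [Fe(acac)3/Ph(iPrO)SiH2] to the 1,1-disubstituted isopropenyl group gives the tertiary C4 radical, which adds to the β-carbon of vinylphosphonium salt 5 (C3–C4 bond); the α-phosphonio radical is reduced by divalent iron to ylide 6, and 6 closes on the C1 aldehyde by an intramolecular Wittig reaction (C1=C2), expelling Ph3PO. The closest known reaction types are the hydrogen-atom-transfer-initiated reductive olefin coupling with its radical–polar crossover annulation variants (Giese addition, then aldol capture of the reduced adduct) and the ionic annulation of vinyltriphenylphosphonium bromide (conjugate addition, then intramolecular Wittig). Ring A is closed by a 6-exo-trig attack of the ylide carbon on the aldehyde, through a cis-fused oxaphosphetane whose syn-elimination can only give the ring cis-alkene. No new stereocentre is formed: the trans ring fusion follows from the trans C10–CHO and C5–CMe2 arms set in steps 1 and 2, and the gem-dimethyl group arises directly from hydrogen-atom delivery to the terminal CH2. Chemoselectivity is needed at three points and is secured by the substrate: the hydrogen atom goes to the electron-rich isopropenyl alkene and not to the electron-poor enone, the nucleophilic tertiary radical prefers the cationic terminal acceptor 5 to the internal trisubstituted enone, and the ylide can only reach the aldehyde because closure on the C9 ketone would give a bridgehead alkene. The medium is aprotic so that 6 is not protonated before it cyclises.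

Step 5
Reactants: 7 dienone
Product: 8 (4aS,8aS)-2,5,5,8a-tetramethyl-4a,5,6,7,8,8a-hexahydronaphthalen-1(4H)-one
Conditions: H2 (3 atm), RhCl(PPh3)3 (5 mol%), benzene/EtOH, rt
Reagents that add atoms: none
Why: Homogeneous hydrogenation with RhCl(PPh3)3 should reduce the cis-disubstituted C1=C2 bond and leave the trisubstituted, conjugated C7=C8 bond, a selectivity well known for this catalyst with carvone-type enones.

Step 6
Reactants: 8 decalin enone; 9 (4-bromobut-1-yn-1-yl)trimethylsilane
Product: 11 methyl (1S,4aS,8aS)-2,5,5,8a-tetramethyl-1-[4-(trimethylsilyl)but-3-yn-1-yl]-1,4,4a,5,6,7,8,8a-octahydronaphthalen-1-yl carbonate (9β-carbonate, 9α-chain), via bromomagnesium alkoxide 10 (not isolated)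
Conditions: 9, Mg, THF (Grignard reagent); anhydrous CeCl3, THF, −78 °C; 8, −78 to 0 °C; then ClCO2Me, DMAP, 0 °C to rt
Reagents that add atoms: methyl chloroformate, COC(=O)Cl
Why: Cerium-promoted Grignard 1,2-addition to the hindered enone carbonyl should take place from the α face, anti to the axial C10 methyl group, to give the 9β-alkoxide 10 (a temporary C9 centre), which is acylated in the same flask by methyl chloroformate.

Step 7
Reactants: 11 tertiary allylic carbonate
Product: 12 14-(trimethylsilyl)-15,16-dinorlabd-7-en-13-yne (5α-H, 9α-H, 10β-CH3)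
Conditions: Pd(OAc)2 (5 mol%), PBu3 (20 mol%), HCO2H, Et3N, 1,4-dioxane, 60 °C
Reagents that add atoms: none
Why: In the palladium-catalysed formate hydrogenolysis of allylic carbonates, zerovalent palladium ionises the 9β-carbonate with inversion to an α-face π-allyl complex and the formate-derived hydride passes from palladium to the more substituted terminus, which should give the less substituted C7=C8 alkene and the C9 centre with 9α-H (net inversion).

Step 8
Reactants: 12 Δ7 silylalkyne
Product: 13 7α,8α-epoxy-14-(trimethylsilyl)-15,16-dinorlabd-13-yne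
Conditions: mCPBA, CH2Cl2, 0 °C
Reagents that add atoms: 3-chloroperoxybenzoic acid, OOC(=O)c1cccc(Cl)c1
Why: Prilezhaev epoxidation of the trisubstituted alkene should occur on the α face, away from the axial C10 methyl group that shields the β face of C8, which sets the C8–O bond α, while the silylalkyne is inert to the peracid.

Step 9
Reactants: 13 epoxide
Product: 15 15,16-dinorlabd-13-yn-8α-ol, via silylated tertiary alcohol 14 (not isolated)
Conditions: LiEt3BH, THF, 0 to 50 °C; then MeOH, K2CO3 (cat.), rt
Reagents that add atoms: none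
Why: SN2 opening of the trisubstituted epoxide by LiEt3BH at the secondary carbon C7 leaves the C8–O bond untouched and so should give the 8α tertiary alcohol with the C8 methyl group β, and base-catalysed methanolysis then cleaves the alkynyl C–Si bond.

Step 10
Reactants: 15 terminal alkyne
Product: 18 (13E)-labd-13-ene-8α,15-diol, via alkenylalane 16 (not isolated), via lithium alkenylalanate 17 (not isolated)
Conditions: AlMe3 (3.5 equiv), Cp2ZrCl2 (25 mol%), CH2Cl2, 0 °C to rt; then n-BuLi, THF, −78 °C; (CH2O)n, −78 °C to rt
Reagents that add atoms: trimethylaluminium, C[Al](C)C; paraformaldehyde (as formaldehyde), C=O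
Why: Zirconium-catalysed Negishi carboalumination adds CH3 and Al syn across the terminal alkyne with the methyl group on the internal carbon, and hydroxymethylation of the derived alanate with retention should give the 13E trisubstituted allylic alcohol, the tertiary hydroxyl being masked in the flask as its aluminium alkoxide.

Step 11
Reactants: 18 diol
Product: 19 (13E)-8α-hydroxylabd-13-en-15-yl acetate (CNP0268033.1)
Conditions: Ac2O, pyridine, DMAP (cat.), CH2Cl2, 0 °C
Reagents that add atoms: acetic anhydride, CC(=O)OC(C)=O
Why: Acylation with Ac2O/pyridine should acetylate the primary allylic alcohol and leave the hindered tertiary C8 hydroxyl free.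

**Compound list**
1 | (R)-(−)-carvone | CC(=C)[C@@H]1CC=C(C)C(=O)C1 | starting material
2 | (5R,6S)-2,6-dimethyl-5-(prop-1-en-2-yl)cyclohex-2-en-1-one (trans-6-methylcarvone) | CC(=C)[C@@H]1CC=C(C)C(=O)[C@H]1C | intermediate
3 | (5S,6R)-6-(hydroxymethyl)-2,6-dimethyl-5-(prop-1-en-2-yl)cyclohex-2-en-1-one | CC(=C)[C@@H]1CC=C(C)C(=O)[C@@]1(C)CO | intermediate
4 | (1R,6S)-1,3-dimethyl-2-oxo-6-(prop-1-en-2-yl)cyclohex-3-ene-1-carbaldehyde | CC(=C)[C@@H]1CC=C(C)C(=O)[C@@]1(C)C=O | intermediate
5 | vinyltriphenylphosphonium bromide | C=C[P+](c1ccccc1)(c1ccccc1)c1ccccc1.[Br-] | starting material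
6 | (1R,6S)-1,3-dimethyl-6-[2-methyl-4-(triphenyl-λ5-phosphanylidene)butan-2-yl]-2-oxocyclohex-3-ene-1-carbaldehyde (phosphonium ylide) | CC(C)(CC=P(c1ccccc1)(c1ccccc1)c1ccccc1)[C@@H]1CC=C(C)C(=O)[C@@]1(C)C=O | intermediate
7 | (4aS,8aS)-2,5,5,8a-tetramethyl-4a,5,6,8a-tetrahydronaphthalen-1(4H)-one | O=C1[C@@]2(C)C=CCC(C)(C)[C@@H]2CC=C1C | intermediate
8 | (4aS,8aS)-2,5,5,8a-tetramethyl-4a,5,6,7,8,8a-hexahydronaphthalen-1(4H)-one | O=C1[C@@]2(C)CCCC(C)(C)[C@@H]2CC=C1C | intermediate
9 | (4-bromobut-1-yn-1-yl)trimethylsilane | C[Si](C)(C)C#CCCBr | starting material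
10 | bromomagnesium (1S,4aS,8aS)-2,5,5,8a-tetramethyl-1-[4-(trimethylsilyl)but-3-yn-1-yl]-1,4,4a,5,6,7,8,8a-octahydronaphthalen-1-olate | Br[Mg]O[C@]1(CCC#C[Si](C)(C)C)[C@@]2(C)CCCC(C)(C)[C@@H]2CC=C1C | intermediate
11 | methyl (1S,4aS,8aS)-2,5,5,8a-tetramethyl-1-[4-(trimethylsilyl)but-3-yn-1-yl]-1,4,4a,5,6,7,8,8a-octahydronaphthalen-1-yl carbonate | COC(=O)O[C@]1(CCC#C[Si](C)(C)C)[C@@]2(C)CCCC(C)(C)[C@@H]2CC=C1C | intermediate
12 | 14-(trimethylsilyl)-15,16-dinorlabd-7-en-13-yne | C[Si](C)(C)C#CCC[C@@H]1[C@@]2(C)CCCC(C)(C)[C@@H]2CC=C1C | intermediate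
13 | 7α,8α-epoxy-14-(trimethylsilyl)-15,16-dinorlabd-13-yne | C[Si](C)(C)C#CCC[C@@H]1[C@@]2(C)CCCC(C)(C)[C@@H]2C[C@H]3O[C@@]13C | intermediate
14 | 14-(trimethylsilyl)-15,16-dinorlabd-13-yn-8α-ol | C[Si](C)(C)C#CCC[C@@H]1[C@@]2(C)CCCC(C)(C)[C@@H]2CC[C@@]1(C)O | intermediate
15 | 15,16-dinorlabd-13-yn-8α-ol | C#CCC[C@@H]1[C@@]2(C)CCCC(C)(C)[C@@H]2CC[C@@]1(C)O | intermediate
16 | (13E)-14-(dimethylalumanyl)-15-norlabd-13-en-8α-ol, O8-dimethylaluminium alkoxide (alkenylalane) | C[Al](C)/C=C(\C)CC[C@@H]1[C@@]2(C)CCCC(C)(C)[C@@H]2CC[C@@]1(C)O[Al](C)C | intermediate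
17 | lithium butyl(dimethyl)alanate of 16 (alkenylalanate) | [Li+].CCCC[Al-](C)(C)/C=C(\C)CC[C@@H]1[C@@]2(C)CCCC(C)(C)[C@@H]2CC[C@@]1(C)O[Al](C)C | intermediate
18 | (13E)-labd-13-ene-8α,15-diol | OC/C=C(\C)CC[C@@H]1[C@@]2(C)CCCC(C)(C)[C@@H]2CC[C@@]1(C)O | intermediate
19 | (13E)-8α-hydroxylabd-13-en-15-yl acetate (CNP0268033.1) | CC(=O)OC/C=C(\C)CC[C@@H]1[C@@]2(C)CCCC(C)(C)[C@@H]2CC[C@@]1(C)O | target

**Step count and risks**
Total steps: 11. Longest linear sequence: 11 steps, from (R)-carvone 1.

Steps most likely to fail:

Step 4. The α-phosphonio radical may be quenched by hydrogen-atom transfer, or ylide 6 protonated by adventitious alcohol, before the Wittig closure; this would stop the sequence at an open-chain phosphonium salt. Iron turnover may also be slow without an alkoxide by-product, and the aldehyde may be hydrosilylated. The fallback uses known chemistry, sets out from 4 and comes back at 7. Aldehyde 4 is coupled with acrolein under the protic reductive olefin coupling conditions [Fe(acac)3, PhSiH3, EtOH/(CH2OH)2, 60 °C] to give the keto dialdehyde (1R,6S)-1,3-dimethyl-6-(2-methyl-5-oxopentan-2-yl)-2-oxocyclohex-3-ene-1-carbaldehyde F1. Piperidinium acetate in warm benzene then effects the intramolecular aldol condensation of the enolisable aldehyde onto the non-enolisable C1 aldehyde, giving the ring A enal (4aS,8aS)-2,5,5,8a-tetramethyl-1-oxo-1,4,4a,5,6,8a-hexahydronaphthalene-7-carbaldehyde F2. Decarbonylation of the enal with stoichiometric RhCl(PPh3)3 in hot toluene returns 7.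

Step 7. The tertiary carbonate may ionise and lose a β-hydrogen to give dienes, or the hydride may be delivered to C7 instead of C9; one step earlier, the hindered tertiary alkoxide may be acylated incompletely. The fallback sets out from 8, bypasses steps 6 and 7, and comes back at 12. Nucleophilic epoxidation of 8 (H2O2, NaOH, MeOH) from the α face gives the 7α,8α-epoxy ketone of 8 F3. Wharton transposition (N2H4·H2O, AcOH, MeOH) gives the allylic alcohol 7α-hydroxy-11,12,13,14,15,16-hexanorlabd-8-ene F4. Esterification with picolinic acid (DCC, DMAP) gives the 7α-picolinate of F4 F5. Copper-mediated anti-SN2′ substitution with the Grignard reagent from 9 (CuBr·SMe2, THF, −40 °C) should enter C9 from the β face, anti to the 7α leaving group, and move the double bond to C7=C8, giving 12.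

Step 9. Hydride attack at C7 cannot follow the trans-diaxial course and may be sluggish, so that base-induced isomerisation of the epoxide to an allylic alcohol competes. The fallback sets out from 12, bypasses steps 8 and 9, and comes back at 14. Mukaiyama hydration of the C7=C8 bond [Co(acac)2, PhSiH3, O2, iPrOH] places the hydroxyl on the tertiary carbon C8 by oxygen capture of the C8 radical from the α face, anti to the axial C10 methyl group, and gives 14, which is desilylated with K2CO3/MeOH to 15 as in step 9.

**Further compounds**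
F1 | step 4 | (1R,6S)-1,3-dimethyl-6-(2-methyl-5-oxopentan-2-yl)-2-oxocyclohex-3-ene-1-carbaldehyde | O=CCCC(C)(C)[C@@H]1CC=C(C)C(=O)[C@@]1(C)C=O
F2 | step 4 | (4aS,8aS)-2,5,5,8a-tetramethyl-1-oxo-1,4,4a,5,6,8a-hexahydronaphthalene-7-carbaldehyde | O=C1[C@@]2(C)C=C(C=O)CC(C)(C)[C@@H]2CC=C1C
F3 | step 7 | 7α,8α-epoxy ketone of 8 (7α,8α-epoxy-11,12,13,14,15,16-hexanorlabdan-9-one) | O=C1[C@@]2(C)CCCC(C)(C)[C@@H]2C[C@H]3O[C@@]13C
F4 | step 7 | 7α-hydroxy-11,12,13,14,15,16-hexanorlabd-8-ene | O[C@@H]1C[C@H]2C(C)(C)CCC[C@]2(C)C=C1C
F5 | step 7 | 7α-picolinate of F4 | O=C(O[C@@H]1C[C@H]2C(C)(C)CCC[C@]2(C)C=C1C)c1ccccn1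
F0 | step 9 | none | none
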